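**Retrosynthetic overview**

- Target ⇒ (MOM off) ⇒ ring C opened at O1–C2: the ring A ortho-phenol adds enantioselectively, in the anti-Markovnikov sense, across a 1,1-disubstituted alkene. This one event closes the chroman and sets C3 as R.
- The 2-aryl-allyl arene ⇒ methylenation of a deoxybenzoin ⇒ Pd-catalysed α-arylation of the ring B methyl ketone with silyl-protected 4-bromoresorcinol (ring A).
- Ring B ketone ⇒ 2,4-dihydroxyacetophenone: C3-prenylation, then chromene annulation with 3-methylbut-2-enal at the only free ortho position.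
- Ring order: rings A and B are bought as benzenes; ring D (the dimethylpyran on ring B) is made first, ring C (the dihydropyran of the chroman) last.

Assumption: which mirror-image form of the thiol catalyst in step 8 gives the R product cannot be predicted and is fixed by a first screen; both forms are equally accessible from D- or L-amino acids.

**Route**

Step 1
Reactants: 1 2,4-dihydroxyacetophenone; 2 prenyl bromide (1-bromo-3-methylbut-2-ene)
Product: 3 1-[2,4-dihydroxy-3-(3-methylbut-2-en-1-yl)phenyl]ethan-1-one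
Conditions: KOH (10% aq), 0 °C → rt
Reagents that add atoms: none
Why: Phenoxide C-alkylation in water places the prenyl group at C3, the carbon flanked by both oxygens; expect roughly one third yield after chromatographic removal of the 5-prenyl and O-prenyl isomers.

Step 2
Reactants: 3 1-[2,4-dihydroxy-3-(3-methylbut-2-en-1-yl)phenyl]ethan-1-one; 4 3-methylbut-2-enal
Product: 5 1-[7-hydroxy-2,2-dimethyl-8-(3-methylbut-2-en-1-yl)-2H-chromen-6-yl]ethan-1-one
Conditions: ethylenediammonium diacetate (10 mol%), xylene, 140 °C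
Reagents that add atoms: none
Why: Knoevenagel-type condensation at C5 (the only free position ortho to the non-chelated 4-OH), dehydration to an ortho-quinone methide and oxa-6π electrocyclisation give the linear 2,2-dimethyl-2H-chromene (ring D).

Step 3
Reactants: 5 1-[7-hydroxy-2,2-dimethyl-8-(3-methylbut-2-en-1-yl)-2H-chromen-6-yl]ethan-1-one
Product: 6 1-[7-(methoxymethoxy)-2,2-dimethyl-8-(3-methylbut-2-en-1-yl)-2H-chromen-6-yl]ethan-1-one
Conditions: NaH, MOMCl, DMF, 0 °C → rt
Reagents that add atoms: chloromethyl methyl ether (MOMCl), COCCl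
Why: Williamson O-alkylation of the chelated, hindered phenoxide; an acetal is chosen because, unlike a silyl group, it cannot migrate to the ketone enolate in step 5 and it survives fluoride in step 7.

Step 4
Reactants: 7 4-bromoresorcinol
Product: 8 1-bromo-2,4-bis(triisopropylsilyloxy)benzene
Conditions: TIPSCl, imidazole, DMF, rt
Reagents that add atoms: triisopropylsilyl chloride (TIPSCl), CC(C)[Si](Cl)(C(C)C)C(C)C
Why: Standard silylation of both phenols; the bulky TIPS ethers tolerate K3PO4 at 100 °C and later leave with fluoride without touching the MOM group.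

Step 5
Reactants: 6 1-[7-(methoxymethoxy)-2,2-dimethyl-8-(3-methylbut-2-en-1-yl)-2H-chromen-6-yl]ethan-1-one; 8 1-bromo-2,4-bis(triisopropylsilyloxy)benzene
Product: 9 2-[2,4-bis(triisopropylsilyloxy)phenyl]-1-[7-(methoxymethoxy)-2,2-dimethyl-8-(3-methylbut-2-en-1-yl)-2H-chromen-6-yl]ethan-1-one
Conditions: Pd(OAc)2 (5 mol%), XPhos (10 mol%), K3PO4, toluene, 100 °C
Reagents that add atoms: none
Why: Pd-catalysed ketone α-arylation (Buchwald–Hartwig type) with a weak base; the ortho-silyloxy group on the aryl partner stops a second arylation, and the prenyl and chromene alkenes are poor Heck acceptors.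

Step 6
Reactants: 9 2-[2,4-bis(triisopropylsilyloxy)phenyl]-1-[7-(methoxymethoxy)-2,2-dimethyl-8-(3-methylbut-2-en-1-yl)-2H-chromen-6-yl]ethan-1-one
Product: 10 6-{3-[2,4-bis(triisopropylsilyloxy)phenyl]prop-1-en-2-yl}-7-(methoxymethoxy)-2,2-dimethyl-8-(3-methylbut-2-en-1-yl)-2H-chromene
Conditions: Cp2TiMe2 (3 equiv), toluene/THF, 70 °C, dark
Reagents that add atoms: dimethyltitanocene (Cp2TiMe2), C[Ti](C)(C1C=CC=C1)C1C=CC=C1
Why: Petasis methylenation; the non-basic titanium methylidene converts the hindered ketone to the alkene without enolising its acidic benzylic CH2 and leaves the silyl ethers, the acetal and the other alkenes alone.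

Step 7
Reactants: 10 6-{3-[2,4-bis(triisopropylsilyloxy)phenyl]prop-1-en-2-yl}-7-(methoxymethoxy)-2,2-dimethyl-8-(3-methylbut-2-en-1-yl)-2H-chromene
Product: 11 4-{2-[7-(methoxymethoxy)-2,2-dimethyl-8-(3-methylbut-2-en-1-yl)-2H-chromen-6-yl]prop-2-en-1-yl}benzene-1,3-diol
Conditions: Bu4NF (2.2 equiv), AcOH (2.2 equiv), THF, 0 °C; chromatography on Et3N-washed silica
Reagents that add atoms: none
Why: Fluoride-driven cleavage of both aryl silyl ethers; the MOM acetal is inert, and the acetic acid buffer is too weak to protonate the electron-rich styrene, which would otherwise cyclise in the Markovnikov sense.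

Step 8
Reactants: 11 4-{2-[7-(methoxymethoxy)-2,2-dimethyl-8-(3-methylbut-2-en-1-yl)-2H-chromen-6-yl]prop-2-en-1-yl}benzene-1,3-diol
Product: 13 (3R)-3-[7-hydroxy-2,2-dimethyl-8-(3-methylbut-2-en-1-yl)-2H-chromen-6-yl]-3,4-dihydro-2H-chromen-7-ol, via MOM-protected isoflavan 12 (not isolated)
Conditions: 9-mesityl-3,6-di-tert-butyl-10-phenylacridinium tetrafluoroborate (5 mol%), N-(2-sulfanylbenzoyl)-prolyl-2-aminoisobutyryl-phenylalanine dimethylamide (15 mol%; Pro and Phe of opposite configuration, in the mirror-image form that delivers the 3R product), DCE (0.02 M), 450 nm LED, −20 °C, Ar; then HCl (1 M in MeOH), rt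
Reagents that add atoms: none
Why: Proposed new method: a catalytic enantioselective anti-Markovnikov hydroaryloxylation in which the excited acridinium oxidises the electron-rich ring B aryl alkene to its radical cation, the ring A ortho-phenol attacks the unsubstituted alkene terminus 6-endo (new O1–C2 bond, ring C closed) because this leaves the tertiary benzylic C3 radical, and that prochiral radical takes a hydrogen atom from the homochiral aryl thiol (S–H about 79 against about 84 kcal/mol for the new C–H), whose peptide backbone hydrogen-bonds the free 7-OH so that H is delivered to one face and C3 is set as R; the thiyl radical is reduced by the acridinyl radical and the thiolate is reprotonated, closing both cycles; the MOM ether keeps the ring B oxygen from competing; the closest known reaction types are the racemic acridinium/thiol anti-Markovnikov hydroetherification of alkenols and enantioselective hydrogen-atom transfer from chiral thiols to prochiral tertiary radicals; the acid stage then removes the MOM group by acetal exchange without touching C3.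

**Compound list**

1 | 2,4-dihydroxyacetophenone | CC(=O)c1ccc(O)cc1O | starting material
2 | prenyl bromide (1-bromo-3-methylbut-2-ene) | CC(C)=CCBr | starting material
3 | 1-[2,4-dihydroxy-3-(3-methylbut-2-en-1-yl)phenyl]ethan-1-one | CC(=O)c1ccc(O)c(CC=C(C)C)c1O | intermediate
4 | 3-methylbut-2-enal | CC(C)=CC=O | starting material
5 | 1-[7-hydroxy-2,2-dimethyl-8-(3-methylbut-2-en-1-yl)-2H-chromen-6-yl]ethan-1-one | CC(=O)c1cc2C=CC(C)(C)Oc2c(CC=C(C)C)c1O | intermediate
6 | 1-[7-(methoxymethoxy)-2,2-dimethyl-8-(3-methylbut-2-en-1-yl)-2H-chromen-6-yl]ethan-1-one | CC(=O)c1cc2C=CC(C)(C)Oc2c(CC=C(C)C)c1OCOC | intermediate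
7 | 4-bromoresorcinol (4-bromobenzene-1,3-diol) | Oc1ccc(Br)c(O)c1 | starting material
8 | 1-bromo-2,4-bis(triisopropylsilyloxy)benzene | CC(C)[Si](Oc1ccc(Br)c(O[Si](C(C)C)(C(C)C)C(C)C)c1)(C(C)C)C(C)C | intermediate
9 | 2-[2,4-bis(triisopropylsilyloxy)phenyl]-1-[7-(methoxymethoxy)-2,2-dimethyl-8-(3-methylbut-2-en-1-yl)-2H-chromen-6-yl]ethan-1-one | O=C(Cc1ccc(O[Si](C(C)C)(C(C)C)C(C)C)cc1O[Si](C(C)C)(C(C)C)C(C)C)c1cc2C=CC(C)(C)Oc2c(CC=C(C)C)c1OCOC | intermediate
10 | 6-{3-[2,4-bis(triisopropylsilyloxy)phenyl]prop-1-en-2-yl}-7-(methoxymethoxy)-2,2-dimethyl-8-(3-methylbut-2-en-1-yl)-2H-chromene | C=C(Cc1ccc(O[Si](C(C)C)(C(C)C)C(C)C)cc1O[Si](C(C)C)(C(C)C)C(C)C)c1cc2C=CC(C)(C)Oc2c(CC=C(C)C)c1OCOC | intermediate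
11 | 4-{2-[7-(methoxymethoxy)-2,2-dimethyl-8-(3-methylbut-2-en-1-yl)-2H-chromen-6-yl]prop-2-en-1-yl}benzene-1,3-diol | C=C(Cc1ccc(O)cc1O)c1cc2C=CC(C)(C)Oc2c(CC=C(C)C)c1OCOC | intermediate
12 | (3R)-3-[7-(methoxymethoxy)-2,2-dimethyl-8-(3-methylbut-2-en-1-yl)-2H-chromen-6-yl]-3,4-dihydro-2H-chromen-7-ol | CC(C)=CCc1c(OCOC)c([C@@H]2COc3cc(O)ccc3C2)cc2c1OC(C)(C)C=C2 | intermediate
13 | (3R)-3-[7-hydroxy-2,2-dimethyl-8-(3-methylbut-2-en-1-yl)-2H-chromen-6-yl]-3,4-dihydro-2H-chromen-7-ol | CC(C)=CCc1c(O)c([C@@H]2COc3cc(O)ccc3C2)cc2c1OC(C)(C)C=C2 | target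

**Step count and risks**

Total step count: 8 (step 8 runs two stages in one flask). Longest linear sequence: 7 (steps 1, 2, 3, 5, 6, 7, 8); step 4 is a one-step side branch.

Step 8 (the proposed new step) is the most likely to fail. The hydrogen-atom transfer may give low ee, or a racemic background transfer from the phenols may compete. The radical cation may also be diverted through the chromene (dimerisation) or the free resorcinol ring. Any stray acid turns 11 into the 2-methyl-2-aryl-2,3-dihydrobenzofuran. The ee should be read on an aliquot of 12 before the acid stage; if HCl/MeOH harms the chromene or prenyl group, TMSOTf/2,2'-bipyridyl is the gentler way to remove the MOM group.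

The fallback uses known chemistry and sets out from 10. Copper-catalysed asymmetric hydroboration of the 1,1-disubstituted aryl alkene (CuCl, DTBM-SEGPHOS in the antipode that gives R, KOtBu cat., HBpin, THF, rt) gives 2-{(2R)-3-[2,4-bis(triisopropylsilyloxy)phenyl]-2-[7-(methoxymethoxy)-2,2-dimethyl-8-(3-methylbut-2-en-1-yl)-2H-chromen-6-yl]propyl}-4,4,5,5-tetramethyl-1,3,2-dioxaborolane F1. Oxidation with NaBO3·4H2O in THF/H2O gives (2R)-3-[2,4-bis(triisopropylsilyloxy)phenyl]-2-[7-(methoxymethoxy)-2,2-dimethyl-8-(3-methylbut-2-en-1-yl)-2H-chromen-6-yl]propan-1-ol F2. Bu4NF/AcOH then frees ring A to give 4-{(2R)-3-hydroxy-2-[7-(methoxymethoxy)-2,2-dimethyl-8-(3-methylbut-2-en-1-yl)-2H-chromen-6-yl]propyl}benzene-1,3-diol F3. Intramolecular Mitsunobu etherification (PPh3, DIAD, THF, 0 °C, high dilution) closes ring C; the MOM group prevents the competing five-membered closure from ring B. The fallback comes back to the route at 12, which is taken to 13 with HCl/MeOH as in the second stage of step 8.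

Step 5 is the second risk. The aryl bromide is electron-rich and ortho-hindered, the ketone is hindered, and any silyl loss from the product would lead to a 2-arylbenzofuran.

The fallback sets out from 6 and avoids hot enolate chemistry. KHMDS and PhNTf2 (THF, −78 °C) give 1-[7-(methoxymethoxy)-2,2-dimethyl-8-(3-methylbut-2-en-1-yl)-2H-chromen-6-yl]ethenyl trifluoromethanesulfonate F4. Negishi coupling (Pd(PPh3)4, THF, rt) with (pinacolatoboryl)methylzinc iodide F5, made from 2-(iodomethyl)-4,4,5,5-tetramethyl-1,3,2-dioxaborolane and Zn dust, gives 2-{2-[7-(methoxymethoxy)-2,2-dimethyl-8-(3-methylbut-2-en-1-yl)-2H-chromen-6-yl]prop-2-en-1-yl}-4,4,5,5-tetramethyl-1,3,2-dioxaborolane F6. Suzuki–Miyaura allyl–aryl coupling of F6 with 8 (Pd(OAc)2, SPhos, K3PO4, THF/H2O, 50 °C) then gives the alkene; both allyl termini are equivalent, so only one product can form. The fallback comes back to the route at 10, bypassing 9 and step 6.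

Step 1 is the third risk. Direct C-prenylation gives a mixture and may not be workable on scale.

The fallback sets out from 1 and replaces C-alkylation by O-alkylation and rearrangement. 3-Chloro-3-methylbut-1-yne (K2CO3, KI, CuI cat., acetone, 60 °C) alkylates the non-chelated 4-OH to give 1-{2-hydroxy-4-[(2-methylbut-3-yn-2-yl)oxy]phenyl}ethan-1-one F7. Semi-hydrogenation (H2, Pd/CaCO3 poisoned with Pb(OAc)2, quinoline, EtOAc) gives 1-{2-hydroxy-4-[(2-methylbut-3-en-2-yl)oxy]phenyl}ethan-1-one F8. Aromatic Claisen rearrangement (N,N-diethylaniline, 190 °C) moves the allyl unit, with inversion to the prenyl form, to C3, the position favoured by the chelate-fixed bond order. The fallback comes back to the route at 3.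

**Further compounds**

F1 | step 8 | 2-{(2R)-3-[2,4-bis(triisopropylsilyloxy)phenyl]-2-[7-(methoxymethoxy)-2,2-dimethyl-8-(3-methylbut-2-en-1-yl)-2H-chromen-6-yl]propyl}-4,4,5,5-tetramethyl-1,3,2-dioxaborolane | CC1(C)OB(C[C@H](Cc2ccc(O[Si](C(C)C)(C(C)C)C(C)C)cc2O[Si](C(C)C)(C(C)C)C(C)C)c2cc3C=CC(C)(C)Oc3c(CC=C(C)C)c2OCOC)OC1(C)C
F2 | step 8 | (2R)-3-[2,4-bis(triisopropylsilyloxy)phenyl]-2-[7-(methoxymethoxy)-2,2-dimethyl-8-(3-methylbut-2-en-1-yl)-2H-chromen-6-yl]propan-1-ol | OC[C@H](Cc1ccc(O[Si](C(C)C)(C(C)C)C(C)C)cc1O[Si](C(C)C)(C(C)C)C(C)C)c1cc2C=CC(C)(C)Oc2c(CC=C(C)C)c1OCOC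
F3 | step 8 | 4-{(2R)-3-hydroxy-2-[7-(methoxymethoxy)-2,2-dimethyl-8-(3-methylbut-2-en-1-yl)-2H-chromen-6-yl]propyl}benzene-1,3-diol | OC[C@H](Cc1ccc(O)cc1O)c1cc2C=CC(C)(C)Oc2c(CC=C(C)C)c1OCOC
F4 | step 5 | 1-[7-(methoxymethoxy)-2,2-dimethyl-8-(3-methylbut-2-en-1-yl)-2H-chromen-6-yl]ethenyl trifluoromethanesulfonate | C=C(OS(=O)(=O)C(F)(F)F)c1cc2C=CC(C)(C)Oc2c(CC=C(C)C)c1OCOC
F5 | step 5 | (pinacolatoboryl)methylzinc iodide | I[Zn]CB1OC(C)(C)C(C)(C)O1
F6 | step 5 | 2-{2-[7-(methoxymethoxy)-2,2-dimethyl-8-(3-methylbut-2-en-1-yl)-2H-chromen-6-yl]prop-2-en-1-yl}-4,4,5,5-tetramethyl-1,3,2-dioxaborolane | C=C(CB1OC(C)(C)C(C)(C)O1)c1cc2C=CC(C)(C)Oc2c(CC=C(C)C)c1OCOC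
F7 | step 1 | 1-{2-hydroxy-4-[(2-methylbut-3-yn-2-yl)oxy]phenyl}ethan-1-one | CC(=O)c1ccc(OC(C)(C)C#C)cc1O
F8 | step 1 | 1-{2-hydroxy-4-[(2-methylbut-3-en-2-yl)oxy]phenyl}ethan-1-one | CC(=O)c1ccc(OC(C)(C)C=C)cc1O
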